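**Strategy.** Ring A (the 3-hydroxy ε-ring) is disconnected at C1–C2 and C5–C6: C2–C3(O)–C4=C5(CH3) is the bis-silyl dienol ether of acetylacetone, and the gem-dimethyl C1 with C6 is isopropylidene Meldrum's acid. One polarity-matched [4+2] annulation joins them; loss of silanol gives an achiral 3-oxo-4-ene spiro ring on which all diene and endo/exo isomers converge. CBS reduction sets C3, whose oxygen then captures one Meldrum carbonyl and so fixes C6. The derived C15 ester serves both end groups: Mitsunobu inversion gives the 3-hydroxy ring and palladium–hydride deoxygenation the unsubstituted ε-ring. Two Wittig reactions with a C10 dialdehyde complete the polyene.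

Key step: step 2

Remark: ring positions are cited in carotenoid numbering (C1 gem-dimethyl carbon, C3 carbinol carbon, C5 methyl-bearing sp2 carbon, C6 chain-bearing carbon; ring B is the unsubstituted ε-ring); 13 and 21 are taken as the commercial E isomers.

Step 1
Reactants: 1 pentane-2,4-dione (acetylacetone)
Product: 3 (3Z)-2,4-bis(trimethylsilyloxy)penta-1,3-diene, via (3Z)-4-(trimethylsilyloxy)pent-3-en-2-one 2 (not isolated)
Conditions: Me3SiOTf (2.2 equiv), Et3N (2.5 equiv), Et2O, 0 °C → rt
Reagents that add atoms: trimethylsilyl trifluoromethanesulfonate, C[Si](C)(C)OS(=O)(=O)C(F)(F)F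
Why: Double silyl enol ether formation by soft enolisation: the first silyl group caps the enol of the diketone and the second can only enolise the terminal methyl, giving the 1,3-bis(silyloxy)diene; its C3=C4 geometry does not matter because that carbon becomes sp3 and is eliminated in step 2.

Step 2
Reactants: 3 (3Z)-2,4-bis(trimethylsilyloxy)penta-1,3-diene; 4 2,2-dimethyl-5-(propan-2-ylidene)-1,3-dioxane-4,6-dione (isopropylidene Meldrum's acid)
Product: 6 3,3,7,11,11-pentamethyl-2,4-dioxaspiro[5.5]undec-7-ene-1,5,9-trione, via bis-silyl cycloadduct 5 (not isolated)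
Conditions: toluene, 0 °C → 40 °C; then 1 M HCl, THF, rt
Reagents that add atoms: none
Why: Normal-electron-demand Diels–Alder reaction of a 1,3-dioxygenated 2-silyloxydiene with a doubly activated alkylidene Meldrum's acid, strongly asynchronous: the CH2 terminus of 3 (largest HOMO coefficient, pushed by both silyloxy groups) bonds to the isopropylidene carbon of 4 (largest LUMO coefficient), and the Meldrum carbon bonds to the silyloxy- and methyl-bearing diene terminus. The six-membered carbocycle closes by suprafacial [4+2] addition or, in the stepwise limit (vinylogous Mukaiyama–Michael addition, then attack of the Meldrum enolate on the silyloxocarbenium ion), by a 6-exo-trig closure; both paths give the same ring. The only stereocentre formed, the silyloxy carbon of 5, is erased when aqueous acid cleaves both silyl groups and the β-hydroxy ketone dehydrates, so diene E/Z and endo/exo isomers converge on achiral 6, whose spiro carbon is not stereogenic. The step needs head-to-tail regioselectivity and closure through carbon, not oxygen: the first is secured by the matched polarity of the two partners, the second because the O-closed hetero-Diels–Alder adduct is a reversible silyl ketene acetal while the carbocycle is the thermodynamic sink fixed by the acid work-up.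

Step 3
Reactants: 6 3,3,7,11,11-pentamethyl-2,4-dioxaspiro[5.5]undec-7-ene-1,5,9-trione
Product: 8 (1R,4S)-5,8,8-trimethyl-3-oxo-2-oxabicyclo[2.2.2]oct-5-ene-4-carboxylic acid, via (9R)-hydroxy spiro dione 7 (not isolated)
Conditions: (S)-1-methyl-3,3-diphenyltetrahydro-1H,3H-pyrrolo[1,2-c][1,3,2]oxazaborole ((S)-Me-CBS, 20 mol%), catecholborane, toluene, −78 °C; then MeOH, Et3N, DMAP (cat.), 40 °C; aq. HCl work-up
Reagents that add atoms: none
Why: Corey–Bakshi–Shibata reduction followed by intramolecular transacylation of the acylal: with the alkenyl side of the enone as the large group the (S)-catalyst should give the (9R)-carbinol 7 from achiral 6 (catalyst control), and its oxygen then opens the Meldrum carbonyl on its own ring face with loss of acetone, which desymmetrises the spiro carbon and so sets the future C6 (4S in 8) relative to C3 (1R).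

Step 4
Reactants: 8 (1R,4S)-5,8,8-trimethyl-3-oxo-2-oxabicyclo[2.2.2]oct-5-ene-4-carboxylic acid
Product: 11 (1R,4S)-5,8,8-trimethyl-2-oxabicyclo[2.2.2]oct-5-en-3-one, via acid chloride 9 (not isolated), via thiohydroxamate ester 10 (not isolated)
Conditions: (COCl)2, DMF (cat.), CH2Cl2, 0 °C → rt; then sodium 2-thioxopyridin-1(2H)-olate, DMAP (cat.), t-BuSH, toluene, visible light, rt
Reagents that add atoms: none
Why: Barton reductive decarboxylation: the thiohydroxamate ester fragments under light to a bridgehead radical that cannot invert within the bicyclo[2.2.2] cage and takes hydrogen from t-BuSH, so CO2H is replaced by H with retention and the C6 configuration set in step 3 is kept.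

Step 5
Reactants: 11 (1R,4S)-5,8,8-trimethyl-2-oxabicyclo[2.2.2]oct-5-en-3-one
Product: 12 (1R,4S)-5,8,8-trimethyl-2-oxabicyclo[2.2.2]oct-5-en-3-ol (lactol)
Conditions: i-Bu2AlH (1.1 equiv), CH2Cl2, −78 °C
Reagents that add atoms: none
Why: Partial reduction of a lactone with i-Bu2AlH at low temperature stops at the aluminium hemiacetal, giving the lactol (a masked cis hydroxy aldehyde) without touching the two bridgehead stereocentres.

Step 6
Reactants: 12 (1R,4S)-5,8,8-trimethyl-2-oxabicyclo[2.2.2]oct-5-en-3-ol; 13 ethyl (2E)-4-(diethoxyphosphoryl)-3-methylbut-2-enoate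
Product: 14 ethyl (2E,4E)-5-[(1S,4R)-4-hydroxy-2,6,6-trimethylcyclohex-2-en-1-yl]-3-methylpenta-2,4-dienoate
Conditions: 13 (2.5 equiv), LiN(SiMe3)2 (2.3 equiv), THF, −78 °C → rt
Reagents that add atoms: none
Why: Horner–Wadsworth–Emmons olefination of the open hydroxy aldehyde form of the lactol with the vinylogous phosphonate anion gives the new C7=C8 bond E (stabilised anion), while base is kept below the phosphonate so that the enolisable C6–H is not touched; a minor 2Z isomer would be removed by chromatography.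

Step 7
Reactants: 14 ethyl (2E,4E)-5-[(1S,4R)-4-hydroxy-2,6,6-trimethylcyclohex-2-en-1-yl]-3-methylpenta-2,4-dienoate
Product: 15 ethyl (2E,4E)-5-[(1S,4S)-4-(benzoyloxy)-2,6,6-trimethylcyclohex-2-en-1-yl]-3-methylpenta-2,4-dienoate
Conditions: PhCO2H, PPh3, diisopropyl azodicarboxylate, THF, 0 °C → rt
Reagents that add atoms: benzoic acid, O=C(O)c1ccccc1
Why: Mitsunobu esterification with SN2 inversion at the allylic C3 carbinol turns the lactone-derived cis relationship into the trans (3S,6S) arrangement of ring A; the benzoate also serves as the allylic leaving group for step 10.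

Step 8
Reactants: 15 ethyl (2E,4E)-5-[(1S,4S)-4-(benzoyloxy)-2,6,6-trimethylcyclohex-2-en-1-yl]-3-methylpenta-2,4-dienoate
Product: 16 (1S,4S)-4-[(1E,3E)-5-hydroxy-3-methylpenta-1,3-dien-1-yl]-3,5,5-trimethylcyclohex-2-en-1-ol
Conditions: i-Bu2AlH (5 equiv), CH2Cl2, −78 °C
Reagents that add atoms: none
Why: i-Bu2AlH reduces the dienoate 1,2 to the primary allylic alcohol and cleaves the benzoate reductively in one operation, leaving alkenes and stereocentres untouched.

Step 9
Reactants: 16 (1S,4S)-4-[(1E,3E)-5-hydroxy-3-methylpenta-1,3-dien-1-yl]-3,5,5-trimethylcyclohex-2-en-1-ol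
Product: 17 {(2E,4E)-5-[(1S,4S)-4-hydroxy-2,6,6-trimethylcyclohex-2-en-1-yl]-3-methylpenta-2,4-dien-1-yl}triphenylphosphonium bromide
Conditions: PPh3·HBr, CH2Cl2, 0 °C → rt
Reagents that add atoms: triphenylphosphine hydrobromide, [Br-].c1ccc(cc1)[PH+](c1ccccc1)c1ccccc1
Why: Allylic phosphonium salt formation with Ph3P·HBr (ionisation to the delocalised pentadienyl cation and capture by PPh3 at the primary terminus): the primary dienylic alcohol ionises far more readily than the isolated ring allylic alcohol, so the C3 carbinol should survive.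

Step 10
Reactants: 15 ethyl (2E,4E)-5-[(1S,4S)-4-(benzoyloxy)-2,6,6-trimethylcyclohex-2-en-1-yl]-3-methylpenta-2,4-dienoate
Product: 18 ethyl (2E,4E)-3-methyl-5-[(1S)-2,6,6-trimethylcyclohex-2-en-1-yl]penta-2,4-dienoate
Conditions: Pd(PPh3)4 (5 mol%), NaBH4, THF, 0 °C → rt
Reagents that add atoms: none
Why: Palladium-catalysed hydrogenolysis of an allylic ester (Tsuji–Trost ionisation by zerovalent palladium, then external hydride from borohydride at the less hindered C3 terminus of the π-allyl complex) removes the oxygen, keeps the C4=C5 double bond in place and leaves the adjacent C6 stereocentre untouched, giving the ring B end group.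

Step 11
Reactants: 18 ethyl (2E,4E)-3-methyl-5-[(1S)-2,6,6-trimethylcyclohex-2-en-1-yl]penta-2,4-dienoate
Product: 19 (2E,4E)-3-methyl-5-[(1S)-2,6,6-trimethylcyclohex-2-en-1-yl]penta-2,4-dien-1-ol
Conditions: i-Bu2AlH (2.5 equiv), CH2Cl2, −78 °C
Reagents that add atoms: none
Why: 1,2-Reduction of the conjugated ester to the primary allylic alcohol with i-Bu2AlH, which does not affect the alkenes or the C6 stereocentre.

Step 12
Reactants: 19 (2E,4E)-3-methyl-5-[(1S)-2,6,6-trimethylcyclohex-2-en-1-yl]penta-2,4-dien-1-ol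
Product: 20 {(2E,4E)-3-methyl-5-[(1S)-2,6,6-trimethylcyclohex-2-en-1-yl]penta-2,4-dien-1-yl}triphenylphosphonium bromide
Conditions: PPh3·HBr, CH2Cl2, 0 °C → rt
Reagents that add atoms: triphenylphosphine hydrobromide, [Br-].c1ccc(cc1)[PH+](c1ccccc1)c1ccccc1
Why: Allylic phosphonium salt formation with Ph3P·HBr as in step 9, through the pentadienyl cation and capture at the primary terminus.

Step 13
Reactants: 17 {(2E,4E)-5-[(1S,4S)-4-hydroxy-2,6,6-trimethylcyclohex-2-en-1-yl]-3-methylpenta-2,4-dien-1-yl}triphenylphosphonium bromide; 21 (2E,4E,6E)-2,7-dimethylocta-2,4,6-trienedial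
Product: 22 (2E,4E,6E,8E,10E,12E)-13-[(1S,4S)-4-hydroxy-2,6,6-trimethylcyclohex-2-en-1-yl]-2,7,11-trimethyltrideca-2,4,6,8,10,12-hexaenal
Conditions: 21 (threefold excess), 1,2-epoxybutane, EtOH, reflux
Reagents that add atoms: none
Why: Wittig olefination with the epoxide as neutral HBr scavenger forms C11=C12 on the ring A side; excess dialdehyde and the lower electrophilicity of the formyl group in the extended polyene 22 favour mono-condensation, and the new disubstituted double bond should settle as E under the thermal conditions.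

Step 14
Reactants: 22 (2E,4E,6E,8E,10E,12E)-13-[(1S,4S)-4-hydroxy-2,6,6-trimethylcyclohex-2-en-1-yl]-2,7,11-trimethyltrideca-2,4,6,8,10,12-hexaenal; 20 {(2E,4E)-3-methyl-5-[(1S)-2,6,6-trimethylcyclohex-2-en-1-yl]penta-2,4-dien-1-yl}triphenylphosphonium bromide
Product: 23 (3S,6S,6'S)-ε,ε-caroten-3-ol (target)
Conditions: 1,2-epoxybutane, EtOH, reflux
Reagents that add atoms: none
Why: Second Wittig olefination joins the two halves at the C11=C12 bond on the ring B side; the disubstituted double bond equilibrates to E at reflux to give the all-E polyene, and the three stereocentres are remote from the reacting centres.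

**Compound list**
1 | pentane-2,4-dione (acetylacetone) | CC(=O)CC(C)=O | starting material
2 | (3Z)-4-(trimethylsilyloxy)pent-3-en-2-one | CC(=O)/C=C(/C)O[Si](C)(C)C | intermediate (not isolated)
3 | (3Z)-2,4-bis(trimethylsilyloxy)penta-1,3-diene | C=C(O[Si](C)(C)C)/C=C(/C)O[Si](C)(C)C | intermediate
4 | 2,2-dimethyl-5-(propan-2-ylidene)-1,3-dioxane-4,6-dione | CC(C)=C1C(=O)OC(C)(C)OC1=O | starting material
5 | 3,3,7,11,11-pentamethyl-7,9-bis(trimethylsilyloxy)-2,4-dioxaspiro[5.5]undec-8-ene-1,5-dione (racemic) | CC1(O[Si](C)(C)C)C=C(O[Si](C)(C)C)CC(C)(C)C12C(=O)OC(C)(C)OC2=O | intermediate (not isolated)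
6 | 3,3,7,11,11-pentamethyl-2,4-dioxaspiro[5.5]undec-7-ene-1,5,9-trione | CC1=CC(=O)CC(C)(C)C12C(=O)OC(C)(C)OC2=O | intermediate
7 | (9R)-9-hydroxy-3,3,7,11,11-pentamethyl-2,4-dioxaspiro[5.5]undec-7-ene-1,5-dione | CC1=C[C@H](O)CC(C)(C)C12C(=O)OC(C)(C)OC2=O | intermediate (not isolated)
8 | (1R,4S)-5,8,8-trimethyl-3-oxo-2-oxabicyclo[2.2.2]oct-5-ene-4-carboxylic acid | O=C1O[C@H]2C=C(C)[C@]1(C(=O)O)C(C)(C)C2 | intermediate
9 | (1R,4R)-5,8,8-trimethyl-3-oxo-2-oxabicyclo[2.2.2]oct-5-ene-4-carbonyl chloride | O=C1O[C@H]2C=C(C)[C@]1(C(Cl)=O)C(C)(C)C2 | intermediate (not isolated)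
10 | 2-thioxopyridin-1(2H)-yl (1R,4R)-5,8,8-trimethyl-3-oxo-2-oxabicyclo[2.2.2]oct-5-ene-4-carboxylate | O=C1O[C@H]2C=C(C)[C@]1(C(=O)On3ccccc3=S)C(C)(C)C2 | intermediate (not isolated)
11 | (1R,4S)-5,8,8-trimethyl-2-oxabicyclo[2.2.2]oct-5-en-3-one | O=C1O[C@H]2C=C(C)[C@@H]1C(C)(C)C2 | intermediate
12 | (1R,4S)-5,8,8-trimethyl-2-oxabicyclo[2.2.2]oct-5-en-3-ol (anomer mixture) | OC1O[C@H]2C=C(C)[C@@H]1C(C)(C)C2 | intermediate
13 | ethyl (2E)-4-(diethoxyphosphoryl)-3-methylbut-2-enoate | CCOC(=O)/C=C(\C)CP(=O)(OCC)OCC | starting material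
14 | ethyl (2E,4E)-5-[(1S,4R)-4-hydroxy-2,6,6-trimethylcyclohex-2-en-1-yl]-3-methylpenta-2,4-dienoate | CCOC(=O)/C=C(C)/C=C/[C@@H]1C(C)=C[C@H](O)CC1(C)C | intermediate
15 | ethyl (2E,4E)-5-[(1S,4S)-4-(benzoyloxy)-2,6,6-trimethylcyclohex-2-en-1-yl]-3-methylpenta-2,4-dienoate | CCOC(=O)/C=C(C)/C=C/[C@@H]1C(C)=C[C@@H](OC(=O)c2ccccc2)CC1(C)C | intermediate
16 | (1S,4S)-4-[(1E,3E)-5-hydroxy-3-methylpenta-1,3-dien-1-yl]-3,5,5-trimethylcyclohex-2-en-1-ol | OC/C=C(C)/C=C/[C@@H]1C(C)=C[C@@H](O)CC1(C)C | intermediate
17 | {(2E,4E)-5-[(1S,4S)-4-hydroxy-2,6,6-trimethylcyclohex-2-en-1-yl]-3-methylpenta-2,4-dien-1-yl}triphenylphosphonium bromide | [Br-].c1ccccc1[P+](c1ccccc1)(c1ccccc1)C/C=C(C)/C=C/[C@@H]1C(C)=C[C@@H](O)CC1(C)C | intermediate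
18 | ethyl (2E,4E)-3-methyl-5-[(1S)-2,6,6-trimethylcyclohex-2-en-1-yl]penta-2,4-dienoate | CCOC(=O)/C=C(C)/C=C/[C@@H]1C(C)=CCCC1(C)C | intermediate
19 | (2E,4E)-3-methyl-5-[(1S)-2,6,6-trimethylcyclohex-2-en-1-yl]penta-2,4-dien-1-ol | OC/C=C(C)/C=C/[C@@H]1C(C)=CCCC1(C)C | intermediate
20 | {(2E,4E)-3-methyl-5-[(1S)-2,6,6-trimethylcyclohex-2-en-1-yl]penta-2,4-dien-1-yl}triphenylphosphonium bromide | [Br-].c1ccccc1[P+](c1ccccc1)(c1ccccc1)C/C=C(C)/C=C/[C@@H]1C(C)=CCCC1(C)C | intermediate
21 | (2E,4E,6E)-2,7-dimethylocta-2,4,6-trienedial | O=C/C(C)=C/C=C/C=C(C)/C=O | starting material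
22 | (2E,4E,6E,8E,10E,12E)-13-[(1S,4S)-4-hydroxy-2,6,6-trimethylcyclohex-2-en-1-yl]-2,7,11-trimethyltrideca-2,4,6,8,10,12-hexaenal | O=C/C(C)=C/C=C/C=C(C)/C=C/C=C(C)/C=C/[C@@H]1C(C)=C[C@@H](O)CC1(C)C | intermediate
23 | (3S,6S,6'S)-ε,ε-caroten-3-ol, all-E | CC1=CCCC(C)(C)[C@@H]1/C=C/C(C)=C/C=C/C(C)=C/C=C/C=C(C)/C=C/C=C(C)/C=C/[C@@H]1C(C)=C[C@@H](O)CC1(C)C | target

**Step count.** Total: 14 steps. Longest linear sequence: 11 steps (steps 1–7, then 8, 9, 13, 14; the ring B branch 1–7, 10, 11, 12, 14 is equally long).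

**Steps most likely to fail**

Step 2. The cycloaddition passes through three contiguous fully substituted carbons, so it may stall after the first C–C bond, close through oxygen (hetero-cycloaddition of the oxadiene), or react at the central carbon of the diene. The fallback is a stepwise Lewis-acid variant that sets out from 3 and commercial dimethyl 2-(propan-2-ylidene)propanedioate. TiCl4-promoted Mukaiyama–Michael addition (CH2Cl2, −78 °C) would give open-chain dimethyl 2-(2-methyl-4,6-dioxoheptan-2-yl)propanedioate F1. Pyridine added to the same flask (TiCl4/pyridine Knoevenagel-type aldol condensation) would close it to dimethyl 2,6,6-trimethyl-4-oxocyclohex-2-ene-1,1-dicarboxylate F2. CBS reduction as in step 3 would give dimethyl (4R)-4-hydroxy-2,6,6-trimethylcyclohex-2-ene-1,1-dicarboxylate F3. NaH (cat.) in toluene would lactonise the ester on the hydroxyl face to methyl (1R,4S)-5,8,8-trimethyl-3-oxo-2-oxabicyclo[2.2.2]oct-5-ene-4-carboxylate F4. LiI in pyridine (SN2 at the ester methyl) would then return to the route at 8.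

Step 4. Activation of the very hindered bridgehead acid may be slow, or the bridgehead radical may fragment before hydrogen transfer. The fallback is an ionic, thermodynamically controlled route that sets out from 8. NaOMe in MeOH would open the lactone to (1S,4R)-4-hydroxy-1-(methoxycarbonyl)-2,6,6-trimethylcyclohex-2-ene-1-carboxylic acid F5. Thermal decarboxylation of this malonic half-acid (DMSO, 130 °C) would give methyl (4R)-4-hydroxy-2,6,6-trimethylcyclohex-2-ene-1-carboxylate F6 as a mixture of C1 epimers. NaOMe (cat.) in refluxing toluene with removal of MeOH would epimerise C1, and since only the cis epimer can lactonise, both epimers would funnel into 11, where the route is rejoined.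

Step 10. The π-allyl palladium complex may undergo β-hydride elimination toward C6 (loss of the stereocentre, diene formation), hydride may be delivered to the wrong allyl terminus, or the dienoate may suffer conjugate reduction. The fallback is a radical deoxygenation that sets out from 14. 1,1'-Thiocarbonyldiimidazole (THF, reflux) would give ethyl (2E,4E)-5-[(1S,4R)-4-(1H-imidazole-1-carbothioyloxy)-2,6,6-trimethylcyclohex-2-en-1-yl]-3-methylpenta-2,4-dienoate F7. Bu3SnH/AIBN in toluene at 80 °C (Barton–McCombie) would generate the C3–C4–C5 allyl radical, which takes hydrogen at the less hindered C3 and returns to the route at 18.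

Further compounds
F1 | step 2 | dimethyl 2-(2-methyl-4,6-dioxoheptan-2-yl)propanedioate | COC(=O)C(C(=O)OC)C(C)(C)CC(=O)CC(C)=O
F2 | step 2 | dimethyl 2,6,6-trimethyl-4-oxocyclohex-2-ene-1,1-dicarboxylate | COC(=O)C1(C(=O)OC)C(C)=CC(=O)CC1(C)C
F3 | step 2 | dimethyl (4R)-4-hydroxy-2,6,6-trimethylcyclohex-2-ene-1,1-dicarboxylate | COC(=O)C1(C(=O)OC)C(C)=C[C@H](O)CC1(C)C
F4 | step 2 | methyl (1R,4S)-5,8,8-trimethyl-3-oxo-2-oxabicyclo[2.2.2]oct-5-ene-4-carboxylate | O=C1O[C@H]2C=C(C)[C@]1(C(=O)OC)C(C)(C)C2
F5 | step 4 | (1S,4R)-4-hydroxy-1-(methoxycarbonyl)-2,6,6-trimethylcyclohex-2-ene-1-carboxylic acid | COC(=O)[C@]1(C(=O)O)C(C)=C[C@H](O)CC1(C)C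
F6 | step 4 | methyl (4R)-4-hydroxy-2,6,6-trimethylcyclohex-2-ene-1-carboxylate (C1 epimers) | COC(=O)C1C(C)=C[C@H](O)CC1(C)C
F7 | step 10 | ethyl (2E,4E)-5-[(1S,4R)-4-(1H-imidazole-1-carbothioyloxy)-2,6,6-trimethylcyclohex-2-en-1-yl]-3-methylpenta-2,4-dienoate | CCOC(=O)/C=C(C)/C=C/[C@@H]1C(C)=C[C@H](OC(=S)n2ccnc2)CC1(C)C
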